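The route rests on disconnecting the cyclopentanone at C1–C8a (azulene numbering: C1 ketone, C3 isopropyl, C3a hydroxyl, C6=C7 alkene, C8 ester oxygen, C8a methyl). The C1 carbonyl and the C8 oxygen flank quaternary C8a as an aldol pair, and C8–O is allylic to C6=C7: the retron of a nitrile oxide added to a 1,3-diene. An intramolecular nitrile oxide cycloaddition onto a cycloheptadienol therefore closes the five-membered ring C1–C2–C3–C3a–C8a last and sets C8a, C8 and the masked aldol in one operation. Its precursor is a γ-hydroxy aldoxime on a tertiary dienol, whose C3a and C3 centres come from a catalytic asymmetric allylboration of 2,5-dimethylcyclohepta-2,4-dienone.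

Key step: step 9

Assumption: the sense of induction of the diol-catalysed allylboration is taken to follow that known for aryl methyl ketones, with the methyl-bearing sp2 arm of dienone 5 in the role of the aryl group; the (S)-diol is written on that basis and its antipode would be used if the opposite carbinol configuration were delivered.

Step 1
Reactants: 1 4-methylanisole
Product: 2 1-methoxy-4-methylcyclohexa-1,4-diene
Conditions: Li, liquid NH3, t-BuOH, THF, −78 to −33 °C; NH4Cl quench
Reagents that add atoms: none
Why: Birch reduction of an anisole protonates ortho and meta to the methoxy group and should deliver the 1-alkoxy-1,4-diene with an isolated enol ether double bond.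

Step 2
Reactants: 2 1-methoxy-4-methylcyclohexa-1,4-diene
Product: 4 2,5-dimethylcyclohepta-2,5-dien-1-one, via chlorocyclopropane 3 (not isolated)
Conditions: CH3CHCl2, n-BuLi, Et2O, −35 °C; then NaHCO3, dioxane/H2O, 90 °C
Reagents that add atoms: 1,1-dichloroethane (CC(Cl)Cl); water (O)
Why: The electrophilic chloro(methyl)carbenoid should add to the more electron-rich enol ether double bond, and alkoxy-assisted opening of the chlorocyclopropane to the allyl cation followed by hydrolysis inserts the methyl-bearing carbon next to the carbonyl (carbene cyclopropanation and cyclopropyl-to-allyl ring expansion).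

Step 3
Reactants: 4 2,5-dimethylcyclohepta-2,5-dien-1-one
Product: 5 2,5-dimethylcyclohepta-2,4-dien-1-one
Conditions: DBU (cat.), toluene, 60 °C
Reagents that add atoms: none
Why: A base-mediated prototropic shift through the extended dienolate should move the isolated double bond into linear conjugation, the thermodynamically preferred 2,4-dienone with two trisubstituted alkenes.

Step 4
Reactants: 6 (E)-4-methylpent-2-ene
Product: 8 diisopropyl [(E)-4-methylpent-2-en-1-yl]boronate, via allylpotassium 7 (not isolated)
Conditions: n-BuLi, KOtBu, THF, −50 °C; B(OiPr)3, −78 °C; HCl/Et2O, −78 °C to rt; distillation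
Reagents that add atoms: triisopropyl borate (CC(C)OB(OC(C)C)OC(C)C)
Why: Superbase metalation of the allylic methyl group keeps the E geometry at low temperature, and the borate traps the allyl anion at its unhindered primary terminus (allylpotassium borylation).

Step 5
Reactants: 5 2,5-dimethylcyclohepta-2,4-dien-1-one; 8 diisopropyl [(E)-4-methylpent-2-en-1-yl]boronate
Product: 10 (1S)-2,5-dimethyl-1-[(3S)-4-methylpent-1-en-3-yl]cyclohepta-2,4-dien-1-ol, via borate ester 9 (not isolated)
Conditions: (S)-3,3'-Br2-BINOL (15 mol %), PhCF3/toluene, −35 °C to rt; aqueous work-up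
Reagents that add atoms: none
Why: Chiral-diol-catalysed allylboration of a ketone through a closed chair transition state should set both centres: E geometry puts isopropyl equatorial and the branched sp2 arm of the ketone equatorial (hydroxyl and isopropyl cis in the later ring), while the boron-bound diol selects the carbonyl face (absolute configuration at C3a and C3).

Step 6
Reactants: 10 (1S)-2,5-dimethyl-1-[(3S)-4-methylpent-1-en-3-yl]cyclohepta-2,4-dien-1-ol
Product: 12 (3R)-3-[(1S)-1-hydroxy-2,5-dimethylcyclohepta-2,4-dien-1-yl]-4-methylpentan-1-ol, via alkylborane 11 (not isolated)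
Conditions: 9-BBN (2.5 equiv), THF, 0 °C to rt; then 3 M NaOH, 30% H2O2, 0 °C
Reagents that add atoms: hydrogen peroxide (OO)
Why: 9-BBN adds anti-Markovnikov to the monosubstituted alkene far faster than to the trisubstituted diene double bonds, and basic peroxide oxidation spares the acid-labile tertiary dienyl alcohol (hydroboration–oxidation).

Step 7
Reactants: 12 (3R)-3-[(1S)-1-hydroxy-2,5-dimethylcyclohepta-2,4-dien-1-yl]-4-methylpentan-1-ol
Product: 14 (4R,5S)-6,9-dimethyl-4-(propan-2-yl)-1-oxaspiro[4.6]undeca-6,8-dien-2-ol, via hydroxy aldehyde 13 (not isolated)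
Conditions: SO3·pyridine, DMSO, iPr2NEt, CH2Cl2, 0 °C
Reagents that add atoms: none
Why: Parikh–Doering oxidation touches only the primary alcohol under basic conditions, and the γ-hydroxy aldehyde should close to the five-membered lactol, which limits over-oxidation.

Step 8
Reactants: 14 (4R,5S)-6,9-dimethyl-4-(propan-2-yl)-1-oxaspiro[4.6]undeca-6,8-dien-2-ol
Product: 15 (3R)-3-[(1S)-1-hydroxy-2,5-dimethylcyclohepta-2,4-dien-1-yl]-4-methylpentanal oxime
Conditions: NH2OH·HCl, NaOAc, EtOH/H2O, rt
Reagents that add atoms: hydroxylamine hydrochloride (NO.Cl)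
Why: Hydroxylamine intercepts the open aldehyde tautomer of the lactol (oxime condensation) in an acetate buffer mild enough for the ionisable tertiary dienyl alcohol.

Step 9
Reactants: 15 (3R)-3-[(1S)-1-hydroxy-2,5-dimethylcyclohepta-2,4-dien-1-yl]-4-methylpentanal oxime
Product: 18 tricyclic isoxazoline (3R,3aS,8R,8aR), via hydroximoyl chloride 16 (not isolated), via nitrile oxide 17 (not isolated)
Conditions: aq. NaOCl, CH2Cl2, 0 °C to rt, 0.01 M, slow addition
Reagents that add atoms: none
Why: Hypochlorite converts the aldoxime into the hydroximoyl chloride and then the nitrile oxide, which adds as a 1,3-dipole in a concerted suprafacial (3+2) cycloaddition across the C8a=C8 double bond of the ring diene, the dipole carbon bonding to C8a and its oxygen to C8. The closest known reaction type is the intramolecular nitrile oxide–alkene cycloaddition of 3-(cycloalk-2-en-1-yl)propanenitrile oxides, used as a masked aldol. The carbocyclic five-membered ring (C1–C2–C3–C3a–C8a) closes in the fused exo mode through the three-atom tether C2–C3–C3a by forming C1–C8a, and the temporary isoxazoline ring (C1=N–O–C8–C8a) closes in the same concerted event by O–C8 bonding. The C8a centre is controlled by the tether, which can reach only the diene face syn to the C3a–C3 bond, so the new C1–C8a bond is cis to C3 and the methyl ends cis to the 3a-hydroxyl (cis-fused hydroazulene); the C8 centre is controlled by the suprafacial course of the cycloaddition, which places the oxygen cis to C1 and trans to the C8a methyl. The step needs site and regioselectivity (C8a=C8 and not C6=C7, carbon to C8a), secured by the tether length and reinforced by the preference of nitrile oxides to place oxygen on the internal carbon of a 1,3-diene, and chemoselectivity over hydroxyl capture and furoxan dimerisation, secured by high dilution, the small linear dipole and the hindered tertiary hydroxyl.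

Step 10
Reactants: 18 tricyclic isoxazoline (3R,3aS,8R,8aR)
Product: 20 (3R,3aS,8R,8aR)-3a,8-dihydroxy-6,8a-dimethyl-3-(propan-2-yl)-3,3a,4,5,8,8a-hexahydroazulen-1(2H)-one, via hydroxy imine 19 (not isolated)
Conditions: Mo(CO)6, MeCN/H2O, 80 °C
Reagents that add atoms: water (O)
Why: Mo(CO)6 should cleave the N–O bond reductively without touching the trisubstituted alkene, and the β-hydroxy imine hydrolyses to the ketone, while quaternary C8a blocks dehydration of the unmasked aldol.

Step 11
Reactants: 20 (3R,3aS,8R,8aR)-3a,8-dihydroxy-6,8a-dimethyl-3-(propan-2-yl)-3,3a,4,5,8,8a-hexahydroazulen-1(2H)-one; 21 4-methoxybenzoyl chloride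
Product: 22 (3R,3aS,8R,8aR)-3a-hydroxy-6,8a-dimethyl-1-oxo-3-(propan-2-yl)-1,2,3,3a,4,5,8,8a-octahydroazulen-8-yl 4-methoxybenzoate
Conditions: Et3N, DMAP (cat.), CH2Cl2, 0 °C to rt
Reagents that add atoms: none
Why: DMAP-catalysed acylation should esterify the secondary allylic C8 hydroxyl and leave the tertiary C3a hydroxyl untouched, with no stereocentre involved (nucleophilic-catalysis esterification).

Compound list
1 | 4-methylanisole | COc1ccc(C)cc1 | starting material
2 | 1-methoxy-4-methylcyclohexa-1,4-diene | COC1=CCC(C)=CC1 | intermediate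
3 | 7-chloro-1-methoxy-4,7-dimethylbicyclo[4.1.0]hept-3-ene (C7 epimers, not isolated) | COC12CC=C(C)CC1C2(C)Cl | intermediate
4 | 2,5-dimethylcyclohepta-2,5-dien-1-one | O=C1CC=C(C)CC=C1C | intermediate
5 | 2,5-dimethylcyclohepta-2,4-dien-1-one | O=C1CCC(C)=CC=C1C | intermediate
6 | (E)-4-methylpent-2-ene | C/C=C/C(C)C | starting material
7 | (E)-4-methylpent-2-en-1-ylpotassium (not isolated) | [K+].[CH2-]/C=C/C(C)C | intermediate
8 | diisopropyl [(E)-4-methylpent-2-en-1-yl]boronate | CC(C)OB(C/C=C/C(C)C)OC(C)C | intermediate
9 | diisopropyl (1S)-2,5-dimethyl-1-[(3S)-4-methylpent-1-en-3-yl]cyclohepta-2,4-dien-1-yl borate (not isolated) | C=C[C@H](C(C)C)[C@@]1(OB(OC(C)C)OC(C)C)CCC(C)=CC=C1C | intermediate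
10 | (1S)-2,5-dimethyl-1-[(3S)-4-methylpent-1-en-3-yl]cyclohepta-2,4-dien-1-ol | C=C[C@H](C(C)C)[C@@]1(O)CCC(C)=CC=C1C | intermediate
11 | 9-{(3R)-3-[(1S)-1-hydroxy-2,5-dimethylcyclohepta-2,4-dien-1-yl]-4-methylpentyl}-9-borabicyclo[3.3.1]nonane (hydroxyl drawn free, not isolated) | C1CC2CCCC(C1)B2CC[C@H](C(C)C)[C@@]1(O)CCC(C)=CC=C1C | intermediate
12 | (3R)-3-[(1S)-1-hydroxy-2,5-dimethylcyclohepta-2,4-dien-1-yl]-4-methylpentan-1-ol | OCC[C@H](C(C)C)[C@@]1(O)CCC(C)=CC=C1C | intermediate
13 | (3R)-3-[(1S)-1-hydroxy-2,5-dimethylcyclohepta-2,4-dien-1-yl]-4-methylpentanal (open tautomer, not isolated) | O=CC[C@H](C(C)C)[C@@]1(O)CCC(C)=CC=C1C | intermediate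
14 | (4R,5S)-6,9-dimethyl-4-(propan-2-yl)-1-oxaspiro[4.6]undeca-6,8-dien-2-ol (lactol, both anomers) | OC1C[C@H](C(C)C)[C@@]2(O1)CCC(C)=CC=C2C | intermediate
15 | (3R)-3-[(1S)-1-hydroxy-2,5-dimethylcyclohepta-2,4-dien-1-yl]-4-methylpentanal oxime (E/Z) | ON=CC[C@H](C(C)C)[C@@]1(O)CCC(C)=CC=C1C | intermediate
16 | (3R)-N-hydroxy-3-[(1S)-1-hydroxy-2,5-dimethylcyclohepta-2,4-dien-1-yl]-4-methylpentanimidoyl chloride (not isolated) | ON=C(Cl)C[C@H](C(C)C)[C@@]1(O)CCC(C)=CC=C1C | intermediate
17 | (3R)-3-[(1S)-1-hydroxy-2,5-dimethylcyclohepta-2,4-dien-1-yl]-4-methylpentanenitrile oxide (not isolated) | [O-][N+]#CC[C@H](C(C)C)[C@@]1(O)CCC(C)=CC=C1C | intermediate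
18 | (3R,3aS,8R,8aR)-6,8a-dimethyl-3-(propan-2-yl)-2,3,4,5,8,8a-hexahydro-8,1-(epoxynitrilo)azulen-3a-ol (isoxazoline: O on C8, C=N at C1, azulene numbering) | O1[C@@H]2C=C(C)CC[C@]3(O)[C@@H](C(C)C)CC(=N1)[C@]23C | intermediate
19 | (3R,3aS,8R,8aR)-1-imino-6,8a-dimethyl-3-(propan-2-yl)-1,2,3,4,5,8-hexahydroazulene-3a,8(8aH)-diol (not isolated) | O[C@@H]1C=C(C)CC[C@]2(O)[C@@H](C(C)C)CC(=N)[C@]12C | intermediate
20 | (3R,3aS,8R,8aR)-3a,8-dihydroxy-6,8a-dimethyl-3-(propan-2-yl)-3,3a,4,5,8,8a-hexahydroazulen-1(2H)-one | O[C@@H]1C=C(C)CC[C@]2(O)[C@@H](C(C)C)CC(=O)[C@]12C | intermediate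
21 | 4-methoxybenzoyl chloride | COc1ccc(C(=O)Cl)cc1 | starting material
22 | (3R,3aS,8R,8aR)-3a-hydroxy-6,8a-dimethyl-1-oxo-3-(propan-2-yl)-1,2,3,3a,4,5,8,8a-octahydroazulen-8-yl 4-methoxybenzoate | COc1ccc(C(=O)O[C@@H]2C=C(C)CC[C@]3(O)[C@@H](C(C)C)CC(=O)[C@]23C)cc1 | target

Total step count: 11. Longest linear sequence: 10 steps (steps 1–3 and 5–11 from 4-methylanisole); step 4 is a one-step branch.

Steps most likely to fail

Risk 1, step 5. The two α-arms of the cyclic dienone differ little in size, so discrimination of the arms and of the carbonyl faces in the closed transition state may be poor, eroding both enantio- and diastereoselectivity; the hindered conjugated ketone may also turn over slowly. The fallback replaces boron–diol catalysis by a chromium-catalysed asymmetric Nozaki–Hiyama–Kishi-type allylation and sets out from dienone 5. (E)-4-Methylpent-2-en-1-ol is converted with PBr3 into (E)-1-bromo-4-methylpent-2-ene F1. F1, CrCl3 (cat.), a chiral oxazoline–amide ligand, Mn powder, Me3SiCl and Et3N in THF should add the γ-carbon of the allylchromium species to 5 through the anti-selective chair transition state and give the trimethylsilyl ether of the homoallylic alcohol F2. K2CO3 in MeOH removes the silyl group and the sequence comes back to the route at 10.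

Risk 2, step 9. Capture of the nitrile oxide by the neighbouring tertiary hydroxyl (cyclic hydroximate) or dimerisation to a furoxan may outrun cycloaddition onto the trisubstituted diene terminus. The fallback masks the hydroxyl so that the dipole meets no internal nucleophile and sets out from oxime 15. Et3SiOTf and 2,6-lutidine give the O-triethylsilyl oxime of the tertiary triethylsilyl ether F3. K2CO3 in MeOH cleaves only the labile oxime silyl group to give the silyl ether oxime F4. Aqueous NaOCl in CH2Cl2 then effects the same cycloaddition to the silylated isoxazoline F5, and HF·pyridine in THF comes back to the route at 18.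

Risk 3, step 2. Carbenoid transfer from 1,1-dichloroethane may be inefficient, and the exo-chloro epimer of the cyclopropane may ionise sluggishly, which would limit the ring expansion. The fallback is the classical dihalocarbene ring expansion followed by cross-coupling and sets out from diene 2. CHBr3 and KOtBu give 7,7-dibromo-1-methoxy-4-methylbicyclo[4.1.0]hept-3-ene F6. AgNO3 in aqueous acetone opens it to 2-bromo-5-methylcyclohepta-2,5-dien-1-one F7. Suzuki–Miyaura methylation (trimethylboroxine, Pd(PPh3)4, K2CO3, dioxane, 90 °C) replaces bromine by methyl and comes back to the route at 4.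

Further compounds
F1 | step 5 | (E)-1-bromo-4-methylpent-2-ene | CC(C)/C=C/CBr
F2 | step 5 | trimethylsilyl ether of (1S)-2,5-dimethyl-1-[(3S)-4-methylpent-1-en-3-yl]cyclohepta-2,4-dien-1-ol | C=C[C@H](C(C)C)[C@@]1(O[Si](C)(C)C)CCC(C)=CC=C1C
F3 | step 9 | O-triethylsilyl oxime of (3R)-3-[(1S)-2,5-dimethyl-1-(triethylsilyloxy)cyclohepta-2,4-dien-1-yl]-4-methylpentanal | CC[Si](CC)(CC)ON=CC[C@H](C(C)C)[C@@]1(O[Si](CC)(CC)CC)CCC(C)=CC=C1C
F4 | step 9 | (3R)-3-[(1S)-2,5-dimethyl-1-(triethylsilyloxy)cyclohepta-2,4-dien-1-yl]-4-methylpentanal oxime | ON=CC[C@H](C(C)C)[C@@]1(O[Si](CC)(CC)CC)CCC(C)=CC=C1C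
F5 | step 9 | 3a-O-triethylsilyl ether of isoxazoline 18 | O1[C@@H]2C=C(C)CC[C@]3(O[Si](CC)(CC)CC)[C@@H](C(C)C)CC(=N1)[C@]23C
F6 | step 2 | 7,7-dibromo-1-methoxy-4-methylbicyclo[4.1.0]hept-3-ene | COC12CC=C(C)CC1C2(Br)Br
F7 | step 2 | 2-bromo-5-methylcyclohepta-2,5-dien-1-one | O=C1CC=C(C)CC=C1Br
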